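The oxolane atoms are O1, C2 (trimethoxyphenyl carbon), C3, C4 and C5 (phenol-ring carbon), and the ring is disconnected at O1–C2 and C3–C4. An enantiopure 1-arylallyl alcohol (O1, C5, C4 and the future C4 methyl) and ethyl propenyl ether (C2, C3 and the C3 methyl) are joined in one flask: iodoacetalisation forms O1–C2 and a 5-exo radical closure forms C3–C4. The step exploits ring oxygen O1 flanked by the benzylic stereocentre C5 and the contiguous methyl-bearing carbons C3 and C4: the C5 aryl group, equatorial in a chair-like transition state, relays its configuration to C4 and C3. C2 stays an acetal, so the trimethoxyphenyl ring enters afterwards through the oxocarbenium ion, anti to both methyls.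

Key step: step 4

Remark: 3-hydroxy-4,5-dimethoxybenzaldehyde, ethyl prop-1-enyl ether (E/Z mixture) and (3,4,5-trimethoxyphenyl)magnesium bromide (THF solution) are taken as catalogue compounds.

Step 1
Reactants: 1 3-hydroxy-4,5-dimethoxybenzaldehyde
Product: 2 3-[(tert-butyldimethylsilyl)oxy]-4,5-dimethoxybenzaldehyde
Conditions: TBSCl, imidazole, DMF, 0 °C to rt
Reagents that add atoms: tert-butyldimethylsilyl chloride, CC(C)(C)[Si](C)(C)Cl
Why: Silylation of the phenol (silyl ether protection) masks the acidic OH against the Grignard reagents and keeps the free phenol ring from being iodinated in step 4; no stereocentre is formed.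

Step 2
Reactants: 2 3-[(tert-butyldimethylsilyl)oxy]-4,5-dimethoxybenzaldehyde
Product: 3 rac-1-{3-[(tert-butyldimethylsilyl)oxy]-4,5-dimethoxyphenyl}prop-2-en-1-ol
Conditions: vinylmagnesium bromide, THF, −78 to 0 °C; aq NH4Cl
Reagents that add atoms: vinylmagnesium bromide, C=C[Mg]Br
Why: Grignard 1,2-addition to the aldehyde installs C4 and the future C4 methyl carbon; the carbinol centre C5 forms racemic and is resolved in step 3.

Step 3
Reactants: 3 rac-1-{3-[(tert-butyldimethylsilyl)oxy]-4,5-dimethoxyphenyl}prop-2-en-1-ol
Product: 4 (S)-1-{3-[(tert-butyldimethylsilyl)oxy]-4,5-dimethoxyphenyl}prop-2-en-1-ol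
Conditions: Novozym 435 (immobilised Candida antarctica lipase B), vinyl acetate, MTBE, 30 °C, stopped just past half conversion
Reagents that add atoms: none
Why: Lipase-catalysed kinetic resolution by irreversible transesterification should acylate the (R)-alcohol (aryl as the large, vinyl as the medium group), so that (S)-4 is recovered and C5 is fixed.

Step 4
Reactants: 4 (S)-1-{3-[(tert-butyldimethylsilyl)oxy]-4,5-dimethoxyphenyl}prop-2-en-1-ol; 5 ethyl prop-1-enyl ether (E/Z mixture)
Product: 7 (2RS,3R,4S,5S)-5-{3-[(tert-butyldimethylsilyl)oxy]-4,5-dimethoxyphenyl}-2-ethoxy-3,4-dimethyloxolane, via iodoacetal 6 (not isolated)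
Conditions: NIS, 2,6-lutidine, CH2Cl2, −40 to 0 °C; then toluene, Bu3SnH, Et3B, air, −78 °C to rt
Reagents that add atoms: none
Why: Iodonium transfer from N-iodosuccinimide to the enol ether gives an α-iodo oxocarbenium ion that the hydroxyl of 4 captures (O1–C2); the triethylborane/air-started stannyl radical chain then abstracts iodine, and the secondary C3 radical adds to the internal vinyl carbon C4 (C3–C4), the primary radical so formed taking hydrogen from Bu3SnH to become the C4 methyl. This is the Ueno–Stork haloacetal radical cyclisation, run without isolation of 6. The single ring closure is 5-exo-trig through a chair-like transition state. C4 is set by C5, whose aryl group sits pseudo-equatorial and so ends trans to the new methyl; C3 is set by the usual preference of a substituent on the radical carbon for the orientation syn to the alkene, which places the two methyls cis; C2 is an epimeric acetal carbon that step 5 makes planar. The step needs iodination of the enol ether in preference to the vinyl group and the arene, which the far higher nucleophilicity of the enol ether secures, and ring closure ahead of hydrogen transfer, which low temperature, dilution and the fast closure of β-oxygenated hexenyl radicals should secure.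

Step 5
Reactants: 7 (2RS,3R,4S,5S)-5-{3-[(tert-butyldimethylsilyl)oxy]-4,5-dimethoxyphenyl}-2-ethoxy-3,4-dimethyloxolane; 8 (3,4,5-trimethoxyphenyl)magnesium bromide
Product: 9 (2R,3R,4S,5S)-5-{3-[(tert-butyldimethylsilyl)oxy]-4,5-dimethoxyphenyl}-3,4-dimethyl-2-(3,4,5-trimethoxyphenyl)oxolane
Conditions: 8, CuBr·SMe2, THF–Et2O, −40 °C; BF3·OEt2, −78 °C; then 7, −78 to −30 °C; aq NH4Cl–NH3
Reagents that add atoms: none
Why: BF3 ionises the exocyclic ethoxy group and the arylcopper reagent adds to the cyclic oxocarbenium ion (Lewis acid-mediated acetal substitution, C-arylation of a lactol ether), inside attack on the envelope with the C4 methyl pseudo-equatorial coming from the face anti to both methyls, so that C2 is set with its aryl group trans to the C3 methyl and cis to the C5 aryl group.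

Step 6
Reactants: 9 (2R,3R,4S,5S)-5-{3-[(tert-butyldimethylsilyl)oxy]-4,5-dimethoxyphenyl}-3,4-dimethyl-2-(3,4,5-trimethoxyphenyl)oxolane
Product: 10 5-[(2S,3S,4R,5R)-3,4-dimethyl-5-(3,4,5-trimethoxyphenyl)oxolan-2-yl]-2,3-dimethoxyphenol (target; 2R,3R,4S,5S in the ring numbering used above)
Conditions: Bu4NF, THF, 0 °C; aq NH4Cl
Reagents that add atoms: none
Why: Fluoride-mediated desilylation frees the phenol under conditions that should leave the two benzylic ether carbons and all four stereocentres untouched.

Compound list
1 | 3-hydroxy-4,5-dimethoxybenzaldehyde | COc1cc(C=O)cc(O)c1OC | starting material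
2 | 3-[(tert-butyldimethylsilyl)oxy]-4,5-dimethoxybenzaldehyde | COc1cc(C=O)cc(O[Si](C)(C)C(C)(C)C)c1OC | intermediate
3 | rac-1-{3-[(tert-butyldimethylsilyl)oxy]-4,5-dimethoxyphenyl}prop-2-en-1-ol | COc1cc(C(O)C=C)cc(O[Si](C)(C)C(C)(C)C)c1OC | intermediate
4 | (S)-1-{3-[(tert-butyldimethylsilyl)oxy]-4,5-dimethoxyphenyl}prop-2-en-1-ol | COc1cc([C@H](C=C)O)cc(O[Si](C)(C)C(C)(C)C)c1OC | intermediate
5 | ethyl prop-1-enyl ether (E/Z mixture) | CC=COCC | starting material
6 | tert-butyl{5-[(1S)-1-(1-ethoxy-2-iodopropoxy)prop-2-en-1-yl]-2,3-dimethoxyphenoxy}dimethylsilane (iodoacetal, mixture at the acetal and iodide carbons) | COc1cc([C@H](C=C)OC(OCC)C(C)I)cc(O[Si](C)(C)C(C)(C)C)c1OC | intermediate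
7 | (2RS,3R,4S,5S)-5-{3-[(tert-butyldimethylsilyl)oxy]-4,5-dimethoxyphenyl}-2-ethoxy-3,4-dimethyloxolane | COc1cc([C@H]2OC(OCC)[C@H](C)[C@@H]2C)cc(O[Si](C)(C)C(C)(C)C)c1OC | intermediate
8 | (3,4,5-trimethoxyphenyl)magnesium bromide | COc1cc([Mg]Br)cc(OC)c1OC | starting material
9 | (2R,3R,4S,5S)-5-{3-[(tert-butyldimethylsilyl)oxy]-4,5-dimethoxyphenyl}-3,4-dimethyl-2-(3,4,5-trimethoxyphenyl)oxolane | COc1cc([C@H]2O[C@@H](c3cc(OC)c(OC)c(OC)c3)[C@H](C)[C@@H]2C)cc(O[Si](C)(C)C(C)(C)C)c1OC | intermediate
10 | 5-[(2S,3S,4R,5R)-3,4-dimethyl-5-(3,4,5-trimethoxyphenyl)oxolan-2-yl]-2,3-dimethoxyphenol | COc1cc([C@H]2O[C@@H](c3cc(OC)c(OC)c(OC)c3)[C@H](C)[C@@H]2C)cc(O)c1OC | target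

Total step count: 6
Longest linear sequence: 6 steps (1 → 2 → 3 → 4 → 7 → 9 → 10)

Steps most likely to fail

Step 4 (key step). Two processes may go wrong. The stannane may transfer hydrogen to the open-chain C3 radical before it closes. The two orientations of the methyl on the radical carbon may be poorly discriminated, because the ethoxy group at C2 is an epimeric mixture and gives no help. The fallback sets out from 4 and comes back at 9. The copper alkoxide of 4 (n-BuLi, then CuI, THF) is allylated at the benzylic terminus of tert-butyl (E)-3-(3,4,5-trimethoxyphenyl)prop-2-enyl carbonate F1, which is made from commercial (E)-3-(3,4,5-trimethoxyphenyl)prop-2-en-1-ol and Boc2O. The catalyst is [Ir(cod)Cl]2 with a binaphthol-derived N,N-bis(1-phenylethyl)phosphoramidite, whose enantiomer is chosen to give the (R) ether carbon. This should furnish the bis-allylic ether F2 with both benzylic centres in place. Hydrogen-atom-transfer reductive cyclisation of this 1,6-diene (Mn(dpm)3, PhSiH3, tert-butyl hydroperoxide, isopropanol, rt) should then form C3–C4 through a chair in which both aryl groups are equatorial. Both vinyl groups become the cis methyl pair, which gives 9 directly and makes step 5 unnecessary.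

Step 5. The Lewis acid may ionise the ring C2–O1 bond instead of the exocyclic C–OEt bond and open the ring, and slow aryl transfer may erode the facial selectivity. The fallback sets out from 7 and comes back at 9. Exchange of the ethoxy group with benzenesulfinic acid and CaCl2 in CH2Cl2 should give the 2-(phenylsulfonyl)oxolane F3. The arylzinc bromide made from 8 and ZnBr2 in THF then displaces the sulfinate at rt through the same oxocarbenium ion (substitution of 2-sulfonyl cyclic ethers by organozinc reagents).

Step 3. The bulky trisubstituted aryl group may slow the acylation and lower the discrimination between the enantiomers, and half of the material is lost in any case. The fallback sets out from 2 and comes back at 4. Divinylzinc (from vinylmagnesium bromide and ZnCl2) is added to aldehyde 2 in toluene at 0 °C with catalytic (−)-3-exo-(dimethylamino)isoborneol. This amino alcohol directs alkyl and alkenyl zinc reagents to the Si face of aryl aldehydes, so the addition should give 4 in one step in place of steps 2 and 3.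

Further compounds
F1 | step 4 | tert-butyl (E)-3-(3,4,5-trimethoxyphenyl)prop-2-enyl carbonate | COc1cc(/C=C/COC(=O)OC(C)(C)C)cc(OC)c1OC
F2 | step 4 | tert-butyl{2,3-dimethoxy-5-[(1S)-1-{[(1R)-1-(3,4,5-trimethoxyphenyl)prop-2-en-1-yl]oxy}prop-2-en-1-yl]phenoxy}dimethylsilane | COc1cc([C@H](C=C)O[C@@H](c2cc(OC)c(OC)c(OC)c2)C=C)cc(O[Si](C)(C)C(C)(C)C)c1OC
F3 | step 5 | (2RS,3R,4S,5S)-5-{3-[(tert-butyldimethylsilyl)oxy]-4,5-dimethoxyphenyl}-3,4-dimethyl-2-(phenylsulfonyl)oxolane | COc1cc([C@H]2OC(S(=O)(=O)c3ccccc3)[C@H](C)[C@@H]2C)cc(O[Si](C)(C)C(C)(C)C)c1OC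
F0 | step 3 | none | none
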